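The numbers in the tables were computed from invented constants; scatter was added.

I began from what was left over in two earlier flasks, with four new flasks to forecast.

| flask | J | Z | remark | time |
|---|---|---|---|---|
| larch | 0.025 M | 9 mM (held) | run made earlier |  |
| birch | 0.22 M | 9 mM (held) | run made earlier |  |
| winter | 0.030 M | 9.0 mM (held) |  | 25 min |
| midnight | 0.060 M | 9.0 mM (held) |  | 25 min |
| summer | 0.12 M | 9.0 mM (held) |  | 25 min |
| dawn | 0.25 M | 9.0 mM (held) |  | 25 min |

| run | time / min | L / % | J / % |
|---|---|---|---|
| larch | 1.00 | 0 | 96.2 |
| larch | 3.00 | 1.5 | 88.3 |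
| larch | 6.00 | 6.4 | 79.5 |
| larch | 8.00 | 8.7 | 73.2 |
| larch | 12.0 | 15.3 | 62.6 |
| birch | 1.00 | 1.0 | 98.6 |
| birch | 2.00 | 0.3 | 98.9 |
| birch | 4.00 | 0.2 | 98.2 |
| birch | 6.00 | 0 | 97.0 |
| birch | 12.0 | 1.2 | 96.0 |

(each reading ± 1 percentage point)

- as a solid, counted per litre of solution: J
- at the start none of J is in solution
- at the start none of Z is in solution
- "hardly changes" means that all values lie within two and a half points (for a concentration: within two and a half percent of the largest)

1. amount of L at the end, in percent of the J charged for winter, midnight, summer, dawn, in this order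
2. the course of these numbers from the first flask to the last (falls, then rises / rises, then falls / rises all the way / hardly changes / falls all the way)

After 12.0 min the larch flask still held 62.6% of its J as solid and the birch flask 96.0%. These look unlike until the balance of J is written in concentration: larch had lost 9.35 mM and birch 8.80 mM, about the same, given that a birch reading scatters by 2.20 mM. So I took the loss as zero order in the charge, at about 0.756 mM min⁻¹.

Folding in time and charge gives N = u t / cJ, which for the winter flask is 0.630, the share of the charge I reckoned to have left the solid by the end. It lies below one, and it shrinks as the charge grows, so at equal time and equal held Z I expected the percentage to go as one over the charge.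

Between 6.00 min and 12.0 min larch gained 8.9 percentage points of L for 17 points of J lost, a share s of 0.527. My reckoning, sN, was therefore 33.2%, 16.6%, 8.30% and 3.98%.

Was one number enough? For larch at 12.0 min sN gives 19.1% against 15.3% read, with a scatter of 1 point, so for larch one number was not enough. For birch it gives 2.17% against 1.2% read, a gap about the size of the scatter.

The forecast gave 33%, 13%, 4% and 1.5%, course falls all the way, holding that “a heavy J load appears to inhibit the step forming L”. My reckoning differs there, since it keeps L per litre the same.

The flasks gave 34.0%, 17.0%, 8.49% and 4.08%, course falls all the way: 10.2 mM of L in winter and 10.2 mM in dawn.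

    E + D → L (k = 0.230 M⁻¹ s⁻¹)
    J ⇌ E, rate k2*(cs2 - [E]) while solid is left; crystals form when [E] > cs2 (solubility = 9.50 mM, k = 0.00210 s⁻¹)
    Z ⇌ D, rate k3*(csat - [D]) (kL = 0.00910 s⁻¹)
    L ⇌ G (K = 0.110, k = 6.70 × 10⁻⁴ s⁻¹)
    E → X (k = 1.70 × 10⁻⁴ s⁻¹)

In the winter flask E was made 1.50 times as fast as it was used at 6.26 min, but it stood at 15.4% at 12.5 min and 16.1% at 25.0 min. N put the share of J off the solid by the end at 63.0% in winter, where 56.8% had left it, and at 7.56% in dawn, where 6.82% had left it.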